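## Structural features

The target 10 is a 2,2'-oxydiphenol: two benzene rings joined by one ether oxygen, each with a free hydroxyl ortho to that bridge, and five bromines in all. Ring A carries OH on C1, Br on C2 and C4, H on C3 and C5, and the bridging oxygen on C6. Ring B carries the bridging oxygen on C1', H on C2', Br on C3', C4' and C5', and OH on C6'. The molecule is flat and achiral, so there are no stereocentres and none that stand next to each other. The fragile elements are the five aryl C–Br bonds, which do not tolerate hydrogenolysis, halogen–metal exchange or the low-valent metal catalysts of most aryl C–O couplings, and the two electron-rich phenols, which are prone to oxidation and over-bromination. The real difficulty is positional: the rings are electronically almost alike, so bromination of the parent diaryl ether cannot decide which ring takes three bromines, and an Ullmann-type ether synthesis would have to single out one C–X bond among several C–Br bonds. The key step exploits the fact that C2 to C5 of ring A (Br, H, Br, H) reproduce C3 to C6 of 3,5-dibromo-2-pyrone, while C1 and C6, the two adjacent oxygen-bearing carbons, can come from the two carbons of an aryloxy ketene acetal that already contains the ether bond to ring B. Ring B has exactly the pattern that electrophilic bromination of a 2-alkoxyphenol delivers, so it can be brominated before the rings are joined.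

## Logic of the disconnections

**10 to 9.** The two O–H bonds of 10 are traced back to two O–Si bonds. The ring A silyl ether is the direct outcome of the ring-forming step, and the same trimethylsilyl group on the ring B oxygen lets both fall off together in dilute acid. A methyl ether on ring B would instead force a boron tribromide demethylation at the end. The gain is a last step that cannot touch the C–Br bonds or the diaryl ether. The demand is only that 9 goes into the hydrolysis without chromatography; partial loss of silicon beforehand is harmless.

**9 to 2 and 6.** Ring A is cut at C1–C2 and C5–C6, after formally adding back trimethylsilanol (which leads to 8) and carbon dioxide (which leads to 7). Fragment 2 holds C2 to C5 with both bromines; fragment 6 holds C1, C6, both oxygens and all of ring B. The cut is made here because no aryl C–O bond then has to be formed in the presence of five bromines, and every substituent of ring A is fixed by the connectivity of the partners. The gain is that a pentabrominated diaryl ether falls into two pieces, neither of which contains ring A as an arene. The demand is regiocontrol (the acetal carbon of 6 must bond to C3 of 2), survival of 6 at the reaction temperature, and onward loss of CO2 and silanol from 7 and 8.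

**6 to 4.** The three O–Si bonds and the C=C bond of 6 are traced back, through 5, to 4; compound 6 is simply the fully silylated enol form of 4. A bis-silyl ketene acetal is made from a carboxylic acid in one flask, its two identical silyloxy groups leave no alkene geometry to control, and silicon doubles as the protecting group of the ring B phenol. The gain is that no separate protection, ester formation or ester hydrolysis is needed. The demand is that phenol and carboxyl are both silylated before the enolization, so that no phenoxide can attack an activated carboxyl group, and that 6 is handled without water.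

**4 to 3.** The three C–Br bonds of 4 are cut. The free hydroxyl directs two bromines to its ortho and para positions and the ether oxygen directs the third to its own para position, which is the ring B pattern. Compound 3 is commercial and already contains the O–CH2–CO2H arm, so neither an O-alkylation nor an exchange of protecting groups between the two oxygens is needed. The gain is ring B with its two-carbon arm in one step. The demand is that the third bromine enters para and not ortho to the ether oxygen, and that bromination stops at three.

**2 to 1.** The C3–Br and C5–Br bonds of 2 are cut and a carboxyl group is put back on C5. Compound 1 is cheap; its carboxyl group marks C5 for ipso substitution, and C3 is the other nucleophilic carbon of the pyrone. The gain is the diene in a single step. The demand is that decarboxylative bromination at C5 and bromination at C3 both go to completion in the same operation.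

## Other disconnections considered

**Alternative 1:** Ring B is cut at C1'–C2' and C4'–C5' and traced to the racemic cyclohexane-1,3-dione A1, ethyl 1-(3,5-dibromo-2-methoxyphenoxy)-2,4-dioxocyclohexane-1-carboxylate.
- *Forward key step:* the stabilized enolate of the aryloxy acetoacetate A2, ethyl 2-(3,5-dibromo-2-methoxyphenoxy)-3-oxobutanoate, would add to ethyl acrylate A3. The methyl ketone enolate of the adduct would then close the six-membered ring by Claisen condensation on the new ester.
- *In favour:* the ether bond is made by simple phenoxide alkylation, the reagents are cheap, and the two enolate steps are robust and scalable.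
- *Against:* A1 holds ring B at the wrong oxidation level and with the wrong heteroatoms. It has an ester to remove from C1', oxygen where bromine belongs on C4', no bromine on C3' and C5', and four hydrogens too many. Removing the ester from a fully substituted carbon that also bears an aryloxy group invites retro-Claisen opening or loss of phenoxide. The exchange of oxygen for bromine must distinguish two carbonyl groups. The brominations needed for aromatization would compete with the still activated ring A. The phenol needed for A2 has its bromines ortho and para to the methoxy group, not to the free hydroxyl, so it needs a protecting group exchange of its own.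
- *Comparison, structure:* the chosen plan delivers ring A aromatic with every substituent in place, whereas A1 is about five operations away from ring B.
- *Comparison, mechanism:* both plans avoid an aryl C–O coupling and are equal on that point. The polar enolate chemistry of alternative 1 is the better of the two in robustness, since it needs neither a moisture-sensitive ketene acetal nor a sealed-tube pericyclic cascade.
- *Comparison, step economy:* alternative 1 is estimated at ten or more steps against five, so it is clearly the weaker.

**Alternative 2:** No ring bond is cut. Four C–Br bonds are disconnected and the fifth bromine is traced to an amino group.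
- *Forward key step:* bromine would substitute the aminodiphenol A5, 5-amino-2-(2-hydroxyphenoxy)phenol, four times. Two bromines flank the amino group on the future ring B and two go ortho and para to the hydroxyl of the future ring A, giving A4, 3-amino-2,4-dibromo-6-(3,5-dibromo-2-hydroxyphenoxy)phenol. Diazotization and CuBr would then turn the amine into the C4' bromine.
- *In favour:* every position follows innate directing effects, the phenols stay free throughout, and the amine marks the one ring B position (para to the ether oxygen) that is least certain in a direct bromination.
- *Against:* A5 must first be assembled, probably by SNAr of a nitrofluoroarene with a protected catechol, reduction and deprotection. The tetrabromination relies on rate differences alone: the position para to the ether oxygen on ring A could take a fifth bromine, and the aminophenol could be oxidized. The Sandmeyer exchange would take place at a doubly ortho-brominated, weakly basic aniline that also carries free phenols.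
- *Comparison, structure:* the chosen plan fixes the ring A bromines by construction, but its own ring B bromination (step 2) depends on the same directing effect that the amine secures more firmly. On that single point alternative 2 is the better.
- *Comparison, mechanism:* substrate-controlled electrophilic substitution is simpler to run than a cycloaddition cascade, but it offers no structural guarantee against over-bromination.
- *Comparison, step economy:* about five to six steps including A5, so the two plans are roughly equal.

**Alternative 3:** The two phenolic C–O bonds, C1–O and C6'–O, are cut. The bis-formate A6, 2,4-dibromo-6-(3,4,5-tribromo-2-formyloxyphenoxy)phenyl formate, is traced to the dialdehyde A7, 2,4-dibromo-6-(3,4,5-tribromo-2-formylphenoxy)benzaldehyde.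
- *Forward key step:* a peracid would add to each formyl group and the aryl group would migrate to oxygen (Dakin-type Baeyer–Villiger oxidation). Mild methanolysis of A6 would then give 10.
- *In favour:* the formyl groups serve twice, as activators for an SNAr ether synthesis and as latent hydroxyls. No protecting group is needed and the end of the route is mild.
- *Against:* the migrating aryl groups are electron-poor (two or three bromines and only an aryloxy donor), so hydride migration to the benzoic acids would compete. Both formyl groups sit between two ortho substituents, which hinders peracid addition. In the building blocks the bromines are ortho and para to the formyl group, against its directing effect, so neither aldehyde is available by simple bromination. In the SNAr step, bromines ortho and para to the formyl group are also activated.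
- *Comparison, structure:* all five bromines have to be bought or built into awkward building blocks, whereas the chosen plan takes them from bromine and from 2.
- *Comparison, mechanism:* the oxidation–rearrangement is operationally easy but electronically mismatched here, while the cycloaddition is electronically matched.
- *Comparison, step economy:* the three steps from the two aldehydes are the equal of the chosen endgame, and the absence of protecting groups is a point on which alternative 3 is the equal or the better. Counting three to four steps for each aldehyde, the whole is longer.

Key step: step 4

Remark on the chemistry: intermediates 7 and 8 are racemic, 7 is expected as a mixture of epimers at the aryloxy-bearing carbon, and all their sp3 centres vanish on aromatization, so their SMILES carry no stereodescriptors; the third bromine in step 2 is assumed to enter para to the ether oxygen, as in the trihalogenation of 2-alkoxyphenols.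

## Steps

Step 1
Reactants: 1 coumalic acid (2-oxo-2H-pyran-5-carboxylic acid)
Product: 2 3,5-dibromo-2H-pyran-2-one
Conditions: NBS (2.5 equiv), LiOAc (1 equiv), MeCN–H2O (9:1), rt
Reagents that add atoms: N-bromosuccinimide, O=C1CCC(=O)N1Br
Why: Hunsdiecker-type bromodecarboxylation combined with ring bromination: C5 and C3 are the two nucleophilic carbons of the pyrone, so Br+ from NBS attacks the lithium carboxylate ipso at C5 with loss of CO2 and substitutes C3–H; acetate only shuttles protons and is returned as LiOAc, and this one-flask conversion of 1 into 2 is an established preparation.

Step 2
Reactants: 3 (2-hydroxyphenoxy)acetic acid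
Product: 4 (3,4,5-tribromo-2-hydroxyphenoxy)acetic acid
Conditions: Br2 (3.3 equiv), AcOH, 20 → 50 °C; aq NaHSO3 quench; NaHCO3 extraction, then acidification
Reagents that add atoms: bromine, BrBr
Why: Electrophilic aromatic bromination under substrate control: the free hydroxyl sends the first two bromines to its ortho and para positions (C3 and C5), the third enters C4, para to the ether oxygen, and C6 stays free because it is meta to the hydroxyl and shielded by the side chain. The basic extraction reopens any lactone formed from the hydroxy acid in the acidic medium.

Step 3
Reactants: 4 (3,4,5-tribromo-2-hydroxyphenoxy)acetic acid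
Product: 6 1,1-bis(trimethylsilyloxy)-2-[3,4,5-tribromo-2-(trimethylsilyloxy)phenoxy]ethene, via trimethylsilyl [3,4,5-tribromo-2-(trimethylsilyloxy)phenoxy]acetate 5 (not isolated)
Conditions: LiN(SiMe3)2 (2.1 equiv), THF, 0 °C; Me3SiCl (4 equiv); then LiN(SiMe3)2 (1.2 equiv), −78 °C → rt; pentane, filtration under Ar, evaporation
Reagents that add atoms: chlorotrimethylsilane, C[Si](C)(C)Cl
Why: O-silylation followed by ester enolization with internal quench, the standard way from a carboxylic acid to a bis(trimethylsilyl) ketene acetal: the dilithium salt is silylated to 5, whose alpha protons are acidified by the aryloxy group, and the enolate formed by the third equivalent of base is trapped on oxygen. The silyl amide is too weak a base to metalate the bromoarene, the phenol is capped before the carboxyl is activated so no lactone can form, and the two identical silyloxy groups leave no E/Z question.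

Step 4
Reactants: 2 3,5-dibromo-2H-pyran-2-one; 6 1,1-bis(trimethylsilyloxy)-2-[3,4,5-tribromo-2-(trimethylsilyloxy)phenoxy]ethene
Product: 9 {2,4-dibromo-6-[3,4,5-tribromo-2-(trimethylsilyloxy)phenoxy]phenoxy}trimethylsilane, via bridged bicyclic lactone 7 (not isolated), via cyclohexa-1,3-diene 8 (not isolated)
Conditions: 6 (2 equiv), toluene, 120 °C, sealed tube, Ar; evaporation
Reagents that add atoms: none
Why: Diene 2 has a low LUMO (lactone carbonyl plus two bromines) and alkene 6 a high HOMO (three oxygen donors), so the two should combine in a concerted, asynchronous inverse-electron-demand Diels–Alder reaction across C3 and C6 of 2, the bond from the aryloxy-bearing carbon of 6 to C6 running ahead of the bond from the acetal carbon to C3. The closest known reaction type is the cycloaddition of electron-poor 2-pyrones with ketene acetals and 1,1,2-trialkoxyethenes, which ends in aryl ethers after loss of CO2 and an alcohol. Ring A is closed by this intermolecular (4+2) cycloaddition, which forms C1–C2 and C5–C6 together inside the bicyclo[2.2.2] lactone 7; retro-(4+2) extrusion of CO2 then leaves the carbocycle as diene 8, and 1,2-elimination of Me3SiOH, driven by aromatization, gives 9. The stereocentres of 7 and 8 are transient, so endo/exo selectivity is irrelevant and no stereocentre has to be controlled. The selectivity that matters is regiochemical: the largest HOMO coefficient of 6 lies on the CH(OAr) carbon, beta to both silyloxy donors, and the largest LUMO coefficient of 2 on C6, the 1,6-acceptor terminus of the dienyl lactone, so the acetal carbon ends up next to the C3 bromine and the aryloxy carbon next to C6–H, as ring A requires. The aromatization is chemoselective by necessity, because only the aryloxy-bearing carbon of 8 carries hydrogen, so silanol and never the ring B phenol can be eliminated. Two equivalents of 6 are used because the released silanol can protonate the ketene acetal; the surplus ends as 4 and is separated after step 5.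

Step 5
Reactants: 9 {2,4-dibromo-6-[3,4,5-tribromo-2-(trimethylsilyloxy)phenoxy]phenoxy}trimethylsilane
Product: 10 2,4-dibromo-6-(3,4,5-tribromo-2-hydroxyphenoxy)phenol (CNP0266564.0)
Conditions: 1 M HCl (cat.), THF–H2O (10:1), rt
Reagents that add atoms: none
Why: Acid-catalysed hydrolysis of aryl trimethylsilyl ethers, among the most labile silyl ethers; the aryl bromides and the diaryl ether are inert to dilute acid at room temperature, and any material already partly desilylated in step 4 converges on 10.

## Compound list

1 | coumalic acid (2-oxo-2H-pyran-5-carboxylic acid) | O=C(O)c1ccc(=O)oc1 | starting material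
2 | 3,5-dibromo-2H-pyran-2-one | O=c1occ(Br)cc1Br | intermediate
3 | (2-hydroxyphenoxy)acetic acid | OC(=O)COc1ccccc1O | starting material
4 | (3,4,5-tribromo-2-hydroxyphenoxy)acetic acid | OC(=O)COc1cc(Br)c(Br)c(Br)c1O | intermediate
5 | trimethylsilyl [3,4,5-tribromo-2-(trimethylsilyloxy)phenoxy]acetate (formed in the flask) | C[Si](C)(C)OC(=O)COc1cc(Br)c(Br)c(Br)c1O[Si](C)(C)C | intermediate
6 | 1,1-bis(trimethylsilyloxy)-2-[3,4,5-tribromo-2-(trimethylsilyloxy)phenoxy]ethene | C[Si](C)(C)OC(O[Si](C)(C)C)=COc1cc(Br)c(Br)c(Br)c1O[Si](C)(C)C | intermediate
7 | 4,7-dibromo-5,5-bis(trimethylsilyloxy)-6-[3,4,5-tribromo-2-(trimethylsilyloxy)phenoxy]-2-oxabicyclo[2.2.2]oct-7-en-3-one (racemic, epimers at C6, formed in the flask) | O=C1OC2C(Br)=CC1(Br)C(O[Si](C)(C)C)(O[Si](C)(C)C)C2Oc3cc(Br)c(Br)c(Br)c3O[Si](C)(C)C | intermediate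
8 | 1,3-dibromo-6,6-bis(trimethylsilyloxy)-5-[3,4,5-tribromo-2-(trimethylsilyloxy)phenoxy]cyclohexa-1,3-diene (racemic, formed in the flask) | BrC1=CC(Br)=CC(Oc2cc(Br)c(Br)c(Br)c2O[Si](C)(C)C)C1(O[Si](C)(C)C)O[Si](C)(C)C | intermediate
9 | {2,4-dibromo-6-[3,4,5-tribromo-2-(trimethylsilyloxy)phenoxy]phenoxy}trimethylsilane | C[Si](C)(C)Oc1c(Br)cc(Br)cc1Oc1cc(Br)c(Br)c(Br)c1O[Si](C)(C)C | intermediate
10 | 2,4-dibromo-6-(3,4,5-tribromo-2-hydroxyphenoxy)phenol | Oc1c(Br)cc(Br)cc1Oc1cc(Br)c(Br)c(Br)c1O | target

## Step count and least certain steps

Total step count: 5. Longest linear sequence: 4 steps (steps 2, 3, 4 and 5, from 3 to 10); step 1 is a one-step branch to 2.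

**Step 4 (key step).** The cycloaddition between a diene activated only by two bromines and a hindered, trisubstituted alkene may be slow. Protonation of 6 by the released silanol or by traces of water, or a stepwise conjugate addition with silyl transfer and opening of the pyrone ring, could then outrun ring formation. Stalling at the stage of 7, if CO2 is not expelled at the chosen temperature, is the second possibility.

Fallback, from 1 and 6 back to 10: the dienophile is kept, the diene is exchanged for the ester-activated pyrone for which this cascade is best established, and the ring A bromines are introduced afterwards.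
- Fischer esterification of 1 (MeOH, H2SO4) gives methyl 2-oxo-2H-pyran-5-carboxylate F1.
- Heating F1 with 6 in toluene should lead, through the bridged lactone methyl 3-oxo-5,5-bis(trimethylsilyloxy)-6-[3,4,5-tribromo-2-(trimethylsilyloxy)phenoxy]-2-oxabicyclo[2.2.2]oct-7-ene-7-carboxylate F2 and, after loss of CO2, the diene methyl 4,4-bis(trimethylsilyloxy)-3-[3,4,5-tribromo-2-(trimethylsilyloxy)phenoxy]cyclohexa-1,5-diene-1-carboxylate F3, to methyl 4-(trimethylsilyloxy)-3-[3,4,5-tribromo-2-(trimethylsilyloxy)phenoxy]benzoate F4. The silyloxy group is expected para to the ester, as is usual for this pyrone.
- LiOH in aqueous THF removes both silyl groups and the methyl ester to give 4-hydroxy-3-(3,4,5-tribromo-2-hydroxyphenoxy)benzoic acid F5.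
- Bromine (2 equiv) in AcOH buffered with NaOAc then brominates the free position ortho to the ring A hydroxyl and replaces the para carboxyl group by bromine with loss of CO2. This is the classical ipso-bromodecarboxylation of 4-hydroxybenzoic acids, and it returns to the route at 10.

**Step 3.** Transfer or loss of the aryl silyl group under the basic conditions, followed by lactonisation of the freed phenoxide onto the silyl ester, and hydrolysis during isolation are the likely failures, because 6 cannot be chromatographed.

Fallback, from 4 back to 10: the ring B oxygen is capped permanently.
- Dimethyl sulfate in aqueous NaOH methylates the phenol (any methyl ester is saponified in the same medium) to give (3,4,5-tribromo-2-methoxyphenoxy)acetic acid F6.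
- LiN(SiMe3)2 and Me3SiCl in THF convert F6, by way of trimethylsilyl (3,4,5-tribromo-2-methoxyphenoxy)acetate F7, into 1,1-bis(trimethylsilyloxy)-2-(3,4,5-tribromo-2-methoxyphenoxy)ethene F8, which contains no aryl silyl ether.
- F8 and 2 under the conditions of step 4 should pass through the bridged lactone 4,7-dibromo-6-(3,4,5-tribromo-2-methoxyphenoxy)-5,5-bis(trimethylsilyloxy)-2-oxabicyclo[2.2.2]oct-7-en-3-one F9 and the diene 1,3-dibromo-5-(3,4,5-tribromo-2-methoxyphenoxy)-6,6-bis(trimethylsilyloxy)cyclohexa-1,3-diene F10 to [2,4-dibromo-6-(3,4,5-tribromo-2-methoxyphenoxy)phenoxy]trimethylsilane F11.
- BBr3 in CH2Cl2 (−78 °C → rt) then cleaves the methyl ether and the silyl ether together and returns to the route at 10.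

**Step 2.** Poor regiocontrol of the third bromination (entry ortho instead of para to the ether oxygen) and over-bromination to a tetrabromide are the risks; isomeric acids would be hard to separate.

Fallback, from 3 back to 4: the para bromine is placed first, under electronic control.
- Acid-catalysed lactonisation of 3 (TsOH, toluene, water separator) gives 2,3-dihydro-1,4-benzodioxin-2-one F12, in which the former phenol oxygen is an aryl ester oxygen and a much weaker donor than the ether oxygen.
- One equivalent of bromine in AcOH should then enter para to the ether oxygen, as in the bromination of O-acylated 2-alkoxyphenols, to give 7-bromo-2,3-dihydro-1,4-benzodioxin-2-one F13.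
- Aqueous NaOH followed by acidification opens the lactone to (4-bromo-2-hydroxyphenoxy)acetic acid F14.
- Two equivalents of bromine then go ortho and para to the liberated hydroxyl, positions about which there is no doubt, and the sequence returns to the route at 4.

## Further compounds

F1 | step 4 | methyl 2-oxo-2H-pyran-5-carboxylate | COC(=O)c1ccc(=O)oc1
F2 | step 4 | methyl 3-oxo-5,5-bis(trimethylsilyloxy)-6-[3,4,5-tribromo-2-(trimethylsilyloxy)phenoxy]-2-oxabicyclo[2.2.2]oct-7-ene-7-carboxylate (racemic, epimers at C6) | O=C1OC2C(C(=O)OC)=CC1C(O[Si](C)(C)C)(O[Si](C)(C)C)C2Oc3cc(Br)c(Br)c(Br)c3O[Si](C)(C)C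
F3 | step 4 | methyl 4,4-bis(trimethylsilyloxy)-3-[3,4,5-tribromo-2-(trimethylsilyloxy)phenoxy]cyclohexa-1,5-diene-1-carboxylate (racemic) | COC(=O)C1=CC(Oc2cc(Br)c(Br)c(Br)c2O[Si](C)(C)C)C(O[Si](C)(C)C)(O[Si](C)(C)C)C=C1
F4 | step 4 | methyl 4-(trimethylsilyloxy)-3-[3,4,5-tribromo-2-(trimethylsilyloxy)phenoxy]benzoate | COC(=O)c1ccc(O[Si](C)(C)C)c(Oc2cc(Br)c(Br)c(Br)c2O[Si](C)(C)C)c1
F5 | step 4 | 4-hydroxy-3-(3,4,5-tribromo-2-hydroxyphenoxy)benzoic acid | OC(=O)c1ccc(O)c(Oc2cc(Br)c(Br)c(Br)c2O)c1
F6 | step 3 | (3,4,5-tribromo-2-methoxyphenoxy)acetic acid | OC(=O)COc1cc(Br)c(Br)c(Br)c1OC
F7 | step 3 | trimethylsilyl (3,4,5-tribromo-2-methoxyphenoxy)acetate | C[Si](C)(C)OC(=O)COc1cc(Br)c(Br)c(Br)c1OC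
F8 | step 3 | 1,1-bis(trimethylsilyloxy)-2-(3,4,5-tribromo-2-methoxyphenoxy)ethene | COc1c(OC=C(O[Si](C)(C)C)O[Si](C)(C)C)cc(Br)c(Br)c1Br
F9 | step 3 | 4,7-dibromo-6-(3,4,5-tribromo-2-methoxyphenoxy)-5,5-bis(trimethylsilyloxy)-2-oxabicyclo[2.2.2]oct-7-en-3-one (racemic, epimers at C6) | O=C1OC2C(Br)=CC1(Br)C(O[Si](C)(C)C)(O[Si](C)(C)C)C2Oc3cc(Br)c(Br)c(Br)c3OC
F10 | step 3 | 1,3-dibromo-5-(3,4,5-tribromo-2-methoxyphenoxy)-6,6-bis(trimethylsilyloxy)cyclohexa-1,3-diene (racemic) | BrC1=CC(Br)=CC(Oc2cc(Br)c(Br)c(Br)c2OC)C1(O[Si](C)(C)C)O[Si](C)(C)C
F11 | step 3 | [2,4-dibromo-6-(3,4,5-tribromo-2-methoxyphenoxy)phenoxy]trimethylsilane | COc1c(Oc2cc(Br)cc(Br)c2O[Si](C)(C)C)cc(Br)c(Br)c1Br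
F12 | step 2 | 2,3-dihydro-1,4-benzodioxin-2-one | O=C1COc2ccccc2O1
F13 | step 2 | 7-bromo-2,3-dihydro-1,4-benzodioxin-2-one | O=C1COc2ccc(Br)cc2O1
F14 | step 2 | (4-bromo-2-hydroxyphenoxy)acetic acid | OC(=O)COc1ccc(Br)cc1O
A1 | alternative 1 | ethyl 1-(3,5-dibromo-2-methoxyphenoxy)-2,4-dioxocyclohexane-1-carboxylate (racemic) | CCOC(=O)C1(Oc2cc(Br)cc(Br)c2OC)CCC(=O)CC1=O
A2 | alternative 1 | ethyl 2-(3,5-dibromo-2-methoxyphenoxy)-3-oxobutanoate (racemic) | CCOC(=O)C(Oc1cc(Br)cc(Br)c1OC)C(C)=O
A3 | alternative 1 | ethyl acrylate | C=CC(=O)OCC
A4 | alternative 2 | 3-amino-2,4-dibromo-6-(3,5-dibromo-2-hydroxyphenoxy)phenol | Nc1c(Br)cc(Oc2cc(Br)cc(Br)c2O)c(O)c1Br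
A5 | alternative 2 | 5-amino-2-(2-hydroxyphenoxy)phenol | Nc1ccc(Oc2ccccc2O)c(O)c1
A6 | alternative 3 | 2,4-dibromo-6-(3,4,5-tribromo-2-formyloxyphenoxy)phenyl formate | O=COc1c(Br)cc(Br)cc1Oc1cc(Br)c(Br)c(Br)c1OC=O
A7 | alternative 3 | 2,4-dibromo-6-(3,4,5-tribromo-2-formylphenoxy)benzaldehyde | O=Cc1c(Br)cc(Br)cc1Oc1cc(Br)c(Br)c(Br)c1C=O
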